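**Plan**
- Cuts: the methylated flavone unit at O1–C2 and C2–C3 (chalcone from aldehyde 21 and acetophenone 26); the apigenin pyranone at O1–C2 and C4–C4a (ynoate 15 on phenol 11); ring A of the apigenin unit at C8–C8a, C6–C7 and C4a–C8a.
- Enabling feature: in ring A of the apigenin unit, C8 carries the aryl group between the oxygenated carbons C7 and C8a, with the C5 oxygen para to it. C7(O)–C8(aryl) maps onto a siloxyalkyne, C8a(O) onto a ketene carbonyl carbon, and C6–C5(OEt)–C4a onto the rest of 3-ethoxycyclobutenone.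
- Forward order: benzoate → aryl siloxyalkyne → ring A by benzannulation (biaryl bond already in place) → apigenin pyranone by oxa-Michael addition and Friedel–Crafts closure → chalcone → second pyranone by oxidative cyclization → BCl3 dealkylation.
- Stereochemistry: the target has no stereocentre; the sp3 centres of the cascade vanish on aromatization and the alkene geometries are erased in the ring closures.

Key step: step 3

Remark: the target SMILES carries no stereodescriptor, so the 3'–8'' biaryl axis is treated as configurationally undefined and no atroposelective step is planned.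

**Step 1**
Reactants: 1 methyl 5-formyl-2-methoxybenzoate
Product: 2 methyl 5-(1,3-dioxolan-2-yl)-2-methoxybenzoate
Conditions: HOCH2CH2OH, p-TsOH·H2O (cat.), toluene, reflux, Dean–Stark
Reagents that add atoms: ethane-1,2-diol, OCCO
Why: Acid-catalysed acetalization with azeotropic removal of water masks the aldehyde, the only group that would not survive the organolithium chemistry of step 2, while the methyl ester is inert.

**Step 2**
Reactants: 2 methyl 5-(1,3-dioxolan-2-yl)-2-methoxybenzoate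
Product: 5 2-{4-methoxy-3-[(triisopropylsilyloxy)ethynyl]phenyl}-1,3-dioxolane, via lithium dibromoenolate 3 (not isolated), via lithium ynolate 4 (not isolated)
Conditions: CH2Br2, lithium 2,2,6,6-tetramethylpiperidide (from the amine and n-BuLi), THF, −78 °C; then n-BuLi, −78 → 25 °C; then i-Pr3SiCl, −78 → 0 °C; non-acidic work-up
Reagents that add atoms: dibromomethane, BrCBr; chlorotri(propan-2-yl)silane, CC(C)[Si](Cl)(C(C)C)C(C)C
Why: Kowalski ester homologation, in which dibromomethyllithium adds to the ester, the derived enolate 3 undergoes bromine–lithium exchange and 1,2-aryl shift to ynolate 4 (aryl now on the carbon that came from dibromomethane, oxygen on the former ester carbon), and the bulky chlorosilane traps the ynolate on oxygen.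

**Step 3**
Reactants: 5 2-{4-methoxy-3-[(triisopropylsilyloxy)ethynyl]phenyl}-1,3-dioxolane; 6 3-ethoxycyclobut-2-en-1-one
Product: 11 2-[5-(1,3-dioxolan-2-yl)-2-methoxyphenyl]-5-ethoxy-3-(triisopropylsilyloxy)phenol, via (1-ethoxyvinyl)ketene 7 (not isolated), via 4-vinylcyclobutenone 8 (not isolated), via dienylketene 9 (not isolated), via cyclohexadienone 10 (not isolated)
Conditions: toluene (degassed), 6 in slight excess, 80 → 110 °C, sealed tube
Reagents that add atoms: none
Why: Heat opens 6 by 4π electrocyclic ring opening to (1-ethoxyvinyl)ketene 7, whose electrophilic carbonyl carbon bonds to the aryl-bearing alkyne carbon while its α-carbon bonds to the siloxy carbon ([2+2] cycloaddition, making C8–C8a and C6–C7 of the apigenin unit) to give 8. Reversible 4π opening of 8 gives dienylketene 9, and ring A closes by thermal disrotatory 6π electrocyclization (C4a–C8a) to dienone 10, which tautomerizes to phenol 11. This is the Danheiser benzannulation of cyclobutenones with siloxyalkynes to resorcinol monosilyl ethers, here applied to a 3-alkoxycyclobutenone and an aryl siloxyalkyne, a pairing that stretches the documented scope. No stereocentre survives, since C4 of 8 is lost on ring opening. The selectivity needed is the orientation of the ketene–alkyne cycloaddition, and it is secured by the oxygen lone pair of the siloxyalkyne, which makes the aryl-bearing carbon the nucleophilic terminus, so the aryl group should end between the new hydroxyl (C8a) and the silyloxy group (C7) with the ethoxy group para (C5). Because the aryl-bearing alkyne carbon stems from dibromomethane and the siloxy carbon from the ester carbon of 2, the hindered biaryl bond exists before the ring does and no arene–arene coupling is required.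

**Step 4**
Reactants: 12 4-isopropoxybenzaldehyde
Product: 13 1-(2,2-dibromoethenyl)-4-isopropoxybenzene
Conditions: CBr4, PPh3, CH2Cl2, 0 °C
Reagents that add atoms: tetrabromomethane, BrC(Br)(Br)Br
Why: Corey–Fuchs dibromo-olefination, in which the ylide formed from CBr4 and PPh3 converts the aldehyde into the 1,1-dibromoalkene.

**Step 5**
Reactants: 13 1-(2,2-dibromoethenyl)-4-isopropoxybenzene
Product: 15 tert-butyl 3-(4-isopropoxyphenyl)prop-2-ynoate, via lithium acetylide 14 (not isolated)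
Conditions: n-BuLi (2.1 equiv), THF, −78 °C; then Boc2O, −78 → 0 °C
Reagents that add atoms: di-tert-butyl dicarbonate, CC(C)(C)OC(=O)OC(=O)OC(C)(C)C
Why: Second stage of the Corey–Fuchs sequence, where bromine–lithium exchange, loss of LiBr and deprotonation give acetylide 14, which is C-acylated by Boc2O to the tert-butyl ynoate.

**Step 6**
Reactants: 11 2-[5-(1,3-dioxolan-2-yl)-2-methoxyphenyl]-5-ethoxy-3-(triisopropylsilyloxy)phenol; 15 tert-butyl 3-(4-isopropoxyphenyl)prop-2-ynoate
Product: 16 tert-butyl (2Z)-3-{2-[5-(1,3-dioxolan-2-yl)-2-methoxyphenyl]-5-ethoxy-3-(triisopropylsilyloxy)phenoxy}-3-(4-isopropoxyphenyl)prop-2-enoate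
Conditions: K2CO3 (0.3 equiv), dry DMF, 70 °C
Reagents that add atoms: none
Why: Base-catalysed oxa-Michael addition of the only free phenol to the ynoate should give the β-aryloxycinnamate by anti addition (an E isomer, if formed, converges under the acid of step 7), the silyl ether and acetal being inert to weak anhydrous base.

**Step 7**
Reactants: 16 tert-butyl (2Z)-3-{2-[5-(1,3-dioxolan-2-yl)-2-methoxyphenyl]-5-ethoxy-3-(triisopropylsilyloxy)phenoxy}-3-(4-isopropoxyphenyl)prop-2-enoate
Product: 19 3-[5-ethoxy-2-(4-isopropoxyphenyl)-4-oxo-7-(triisopropylsilyloxy)-4H-chromen-8-yl]-4-methoxybenzaldehyde, via carboxylic acid 17 (not isolated), via flavone acetal 18 (not isolated)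
Conditions: CF3CO2H, CH2Cl2, 0 → 25 °C; then (CF3CO)2O, 0 → 25 °C; then 1 M aq. HCl, THF, 25 °C
Reagents that add atoms: water, O
Why: Acidolysis of the tert-butyl ester, activation of acid 17 as the mixed trifluoroacetic anhydride and intramolecular Friedel–Crafts acylation at the single free position ortho to the enol-ether oxygen (C4a, the tether cannot reach C6) close the pyranone, and aqueous acid then hydrolyses the dioxolane.

**Step 8**
Reactants: 19 3-[5-ethoxy-2-(4-isopropoxyphenyl)-4-oxo-7-(triisopropylsilyloxy)-4H-chromen-8-yl]-4-methoxybenzaldehyde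
Product: 21 3-[5-ethoxy-7-isopropoxy-2-(4-isopropoxyphenyl)-4-oxo-4H-chromen-8-yl]-4-methoxybenzaldehyde, via cesium phenoxide 20 (not isolated)
Conditions: CsF, 2-bromopropane, DMF, 50 °C
Reagents that add atoms: 2-bromopropane, CC(C)Br
Why: Fluoride cleaves the aryl silyl ether and phenoxide 20 is O-alkylated in the same flask (desilylative Williamson etherification), replacing a group that would not survive the hydroxide of step 11 by an isopropyl ether that falls with the other one in step 13.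

**Step 9**
Reactants: 22 2,6-dimethoxytoluene
Product: 24 3,5-dimethoxy-4-methylphenol, via arylboronic ester 23 (not isolated)
Conditions: [Ir(OMe)(cod)]2 (cat.), 4,4'-di-tert-butyl-2,2'-bipyridine (cat.), B2pin2, THF, 80 °C; then KHSO5 (as 2KHSO5·KHSO4·K2SO4), acetone/H2O, 25 °C
Reagents that add atoms: potassium peroxymonosulfate, [K+].[O-]S(=O)(=O)OO
Why: Sterically governed iridium-catalysed C–H borylation should occur at the only ring position with no ortho substituent (para to the methyl group), and oxidation of the C–B bond in the same flask gives the phenol.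

**Step 10**
Reactants: 24 3,5-dimethoxy-4-methylphenol
Product: 26 1-(6-hydroxy-2,4-dimethoxy-3-methylphenyl)ethan-1-one, via difluoroboron chelate 25 (not isolated)
Conditions: Ac2O, BF3·OEt2, 80 °C; then H2O/EtOH, reflux
Reagents that add atoms: acetic anhydride, CC(=O)OC(C)=O
Why: BF3-mediated C-acetylation (Fries-type) of the symmetrical phenol can only take one of the two equivalent ortho positions because the para position carries the methyl group, and the ketone is held as chelate 25 until hydrolysis.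

**Step 11**
Reactants: 21 3-[5-ethoxy-7-isopropoxy-2-(4-isopropoxyphenyl)-4-oxo-4H-chromen-8-yl]-4-methoxybenzaldehyde; 26 1-(6-hydroxy-2,4-dimethoxy-3-methylphenyl)ethan-1-one
Product: 27 (2E)-3-{3-[5-ethoxy-7-isopropoxy-2-(4-isopropoxyphenyl)-4-oxo-4H-chromen-8-yl]-4-methoxyphenyl}-1-(6-hydroxy-2,4-dimethoxy-3-methylphenyl)prop-2-en-1-one
Conditions: KOH, EtOH/THF, 25 °C
Reagents that add atoms: none
Why: Claisen–Schmidt condensation of the methyl ketone enolate with the non-enolizable aryl aldehyde should give the (E)-chalcone, and any flavanone formed by ring closure converges in step 12.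

**Step 12**
Reactants: 27 (2E)-3-{3-[5-ethoxy-7-isopropoxy-2-(4-isopropoxyphenyl)-4-oxo-4H-chromen-8-yl]-4-methoxyphenyl}-1-(6-hydroxy-2,4-dimethoxy-3-methylphenyl)prop-2-en-1-one
Product: 28 8-[5-(5,7-dimethoxy-6-methyl-4-oxo-4H-chromen-2-yl)-2-methoxyphenyl]-5-ethoxy-7-isopropoxy-2-(4-isopropoxyphenyl)-4H-chromen-4-one
Conditions: I2 (10 mol %), DMSO, 130 °C
Reagents that add atoms: none
Why: Iodine-catalysed oxidative cyclization of the 2'-hydroxychalcone (oxa-Michael closure, α-iodination and loss of HI, with DMSO reoxidising iodide) gives the second flavone.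

**Step 13**
Reactants: 28 8-[5-(5,7-dimethoxy-6-methyl-4-oxo-4H-chromen-2-yl)-2-methoxyphenyl]-5-ethoxy-7-isopropoxy-2-(4-isopropoxyphenyl)-4H-chromen-4-one
Product: 29 taiwanhomoflavone A
Conditions: BCl3 (excess), CH2Cl2, −78 → 25 °C; then MeOH, H2O
Reagents that add atoms: none
Why: BCl3 should cleave the two isopropyl ethers (secondary alkyl) and the two alkoxy groups peri to a carbonyl (chelation-assisted), while the non-chelated methyl ethers at C7 of the methylated unit and on ring B stay.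

**Compound list**
1 | methyl 5-formyl-2-methoxybenzoate | COC(=O)c1cc(C=O)ccc1OC | starting material
2 | methyl 5-(1,3-dioxolan-2-yl)-2-methoxybenzoate | COC(=O)c1cc(C2OCCO2)ccc1OC | intermediate
3 | lithium 2,2-dibromo-1-[5-(1,3-dioxolan-2-yl)-2-methoxyphenyl]ethen-1-olate | [Li+].[O-]C(=C(Br)Br)c1cc(C2OCCO2)ccc1OC | intermediate
4 | lithium 2-[5-(1,3-dioxolan-2-yl)-2-methoxyphenyl]ethyn-1-olate | [Li+].[O-]C#Cc1cc(C2OCCO2)ccc1OC | intermediate
5 | 2-{4-methoxy-3-[(triisopropylsilyloxy)ethynyl]phenyl}-1,3-dioxolane | COc1ccc(C2OCCO2)cc1C#CO[Si](C(C)C)(C(C)C)C(C)C | intermediate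
6 | 3-ethoxycyclobut-2-en-1-one | CCOC1=CC(=O)C1 | starting material
7 | 3-ethoxybuta-1,3-dien-1-one, (1-ethoxyvinyl)ketene | C=C(OCC)C=C=O | intermediate
8 | 2-[5-(1,3-dioxolan-2-yl)-2-methoxyphenyl]-4-(1-ethoxyethenyl)-3-(triisopropylsilyloxy)cyclobut-2-en-1-one (racemic) | C=C(OCC)C1C(=O)C(c2cc(C3OCCO3)ccc2OC)=C1O[Si](C(C)C)(C(C)C)C(C)C | intermediate
9 | (3E)-2-[5-(1,3-dioxolan-2-yl)-2-methoxyphenyl]-5-ethoxy-3-(triisopropylsilyloxy)hexa-1,3,5-trien-1-one | O=C=C(c1cc(C2OCCO2)ccc1OC)\C(O[Si](C(C)C)(C(C)C)C(C)C)=C/C(OCC)=C | intermediate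
10 | 2-[5-(1,3-dioxolan-2-yl)-2-methoxyphenyl]-5-ethoxy-3-(triisopropylsilyloxy)cyclohexa-2,4-dien-1-one | O=C1CC(OCC)=CC(O[Si](C(C)C)(C(C)C)C(C)C)=C1c1cc(C2OCCO2)ccc1OC | intermediate
11 | 2-[5-(1,3-dioxolan-2-yl)-2-methoxyphenyl]-5-ethoxy-3-(triisopropylsilyloxy)phenol | COc1ccc(C2OCCO2)cc1-c1c(O)cc(OCC)cc1O[Si](C(C)C)(C(C)C)C(C)C | intermediate
12 | 4-isopropoxybenzaldehyde | CC(C)Oc1ccc(C=O)cc1 | starting material
13 | 1-(2,2-dibromoethenyl)-4-isopropoxybenzene | CC(C)Oc1ccc(C=C(Br)Br)cc1 | intermediate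
14 | lithium (4-isopropoxyphenyl)ethynide | [Li+].[C-]#Cc1ccc(OC(C)C)cc1 | intermediate
15 | tert-butyl 3-(4-isopropoxyphenyl)prop-2-ynoate | CC(C)Oc1ccc(C#CC(=O)OC(C)(C)C)cc1 | intermediate
16 | tert-butyl (2Z)-3-{2-[5-(1,3-dioxolan-2-yl)-2-methoxyphenyl]-5-ethoxy-3-(triisopropylsilyloxy)phenoxy}-3-(4-isopropoxyphenyl)prop-2-enoate | CC(C)Oc1ccc(cc1)/C(Oc1cc(OCC)cc(O[Si](C(C)C)(C(C)C)C(C)C)c1-c1cc(C2OCCO2)ccc1OC)=C/C(=O)OC(C)(C)C | intermediate
17 | (2Z)-3-{2-[5-(1,3-dioxolan-2-yl)-2-methoxyphenyl]-5-ethoxy-3-(triisopropylsilyloxy)phenoxy}-3-(4-isopropoxyphenyl)prop-2-enoic acid | CC(C)Oc1ccc(cc1)/C(Oc1cc(OCC)cc(O[Si](C(C)C)(C(C)C)C(C)C)c1-c1cc(C2OCCO2)ccc1OC)=C/C(=O)O | intermediate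
18 | 8-[5-(1,3-dioxolan-2-yl)-2-methoxyphenyl]-5-ethoxy-2-(4-isopropoxyphenyl)-7-(triisopropylsilyloxy)-4H-chromen-4-one | CCOc1cc(O[Si](C(C)C)(C(C)C)C(C)C)c(-c2cc(C3OCCO3)ccc2OC)c2oc(-c3ccc(OC(C)C)cc3)cc(=O)c12 | intermediate
19 | 3-[5-ethoxy-2-(4-isopropoxyphenyl)-4-oxo-7-(triisopropylsilyloxy)-4H-chromen-8-yl]-4-methoxybenzaldehyde | CCOc1cc(O[Si](C(C)C)(C(C)C)C(C)C)c(-c2cc(C=O)ccc2OC)c2oc(-c3ccc(OC(C)C)cc3)cc(=O)c12 | intermediate
20 | cesium 5-ethoxy-8-(5-formyl-2-methoxyphenyl)-2-(4-isopropoxyphenyl)-4-oxo-4H-chromen-7-olate | [Cs+].CCOc1cc([O-])c(-c2cc(C=O)ccc2OC)c2oc(-c3ccc(OC(C)C)cc3)cc(=O)c12 | intermediate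
21 | 3-[5-ethoxy-7-isopropoxy-2-(4-isopropoxyphenyl)-4-oxo-4H-chromen-8-yl]-4-methoxybenzaldehyde | CCOc1cc(OC(C)C)c(-c2cc(C=O)ccc2OC)c2oc(-c3ccc(OC(C)C)cc3)cc(=O)c12 | intermediate
22 | 2,6-dimethoxytoluene | COc1cccc(OC)c1C | starting material
23 | 2-(3,5-dimethoxy-4-methylphenyl)-4,4,5,5-tetramethyl-1,3,2-dioxaborolane | COc1cc(B2OC(C)(C)C(C)(C)O2)cc(OC)c1C | intermediate
24 | 3,5-dimethoxy-4-methylphenol | COc1cc(O)cc(OC)c1C | intermediate
25 | difluoroboron O,O-chelate of 1-(6-hydroxy-2,4-dimethoxy-3-methylphenyl)ethan-1-one | CC1=[O+][B-](F)(F)Oc2cc(OC)c(C)c(OC)c12 | intermediate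
26 | 1-(6-hydroxy-2,4-dimethoxy-3-methylphenyl)ethan-1-one | CC(=O)c1c(O)cc(OC)c(C)c1OC | intermediate
27 | (2E)-3-{3-[5-ethoxy-7-isopropoxy-2-(4-isopropoxyphenyl)-4-oxo-4H-chromen-8-yl]-4-methoxyphenyl}-1-(6-hydroxy-2,4-dimethoxy-3-methylphenyl)prop-2-en-1-one | CCOc1cc(OC(C)C)c(-c2cc(/C=C/C(=O)c3c(O)cc(OC)c(C)c3OC)ccc2OC)c2oc(-c3ccc(OC(C)C)cc3)cc(=O)c12 | intermediate
28 | 8-[5-(5,7-dimethoxy-6-methyl-4-oxo-4H-chromen-2-yl)-2-methoxyphenyl]-5-ethoxy-7-isopropoxy-2-(4-isopropoxyphenyl)-4H-chromen-4-one | CCOc1cc(OC(C)C)c(-c2cc(-c3cc(=O)c4c(OC)c(C)c(OC)cc4o3)ccc2OC)c2oc(-c3ccc(OC(C)C)cc3)cc(=O)c12 | intermediate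
29 | taiwanhomoflavone A, 5,7-dihydroxy-8-[5-(5-hydroxy-7-methoxy-6-methyl-4-oxo-4H-chromen-2-yl)-2-methoxyphenyl]-2-(4-hydroxyphenyl)-4H-chromen-4-one | COc1ccc(-c2cc(=O)c3c(O)c(C)c(OC)cc3o2)cc1-c1c(O)cc(O)c2c(=O)cc(-c3ccc(O)cc3)oc12 | target

**Count**
Total steps: 13. Longest linear sequence: 9 (steps 1, 2, 3, 6, 7, 8, 11, 12, 13).

**Steps most likely to fail**

Step 3. The donor-stabilised cyclobutenone may open too slowly, so that at the temperature needed the siloxyalkyne isomerises by 1,3-silyl shift to a silylketene, the cyclobutenone oligomerises, or the product phenol is acylated by the vinylketene. The fallback generates the same vinylketene without heat; it sets out from 5 and returns at 11. 1-Ethoxyvinyllithium (ethyl vinyl ether, t-BuLi) is acylated with N-methoxy-N-methylacetamide to 3-ethoxybut-3-en-2-one F1. Its lithium enolate (LiN(SiMe3)2) is trifluoroacetylated with 2,2,2-trifluoroethyl trifluoroacetate to 5-ethoxy-1,1,1-trifluorohex-5-ene-2,4-dione F2. Detrifluoroacetylative diazo transfer (methanesulfonyl azide, Et3N) gives 1-diazo-3-ethoxybut-3-en-2-one F3. Irradiation of F3 with 5 in CH2Cl2 at 25 °C should trigger a photochemical Wolff rearrangement to ketene 7, and gentle warming completes the cascade to 11.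

Step 6. Conjugate addition of a hindered ortho-arylated phenoxide to an ynoate deactivated by its para-alkoxy group may be slow, and prolonged heating invites silyl transfer between phenoxides (then double addition) or C-alkylation of the electron-rich ring. The fallback builds the pyranone from a carbonyl placed by chelation and also bypasses step 7; it sets out from 11 and returns at 19. Ortho-formylation with MgCl2, Et3N and paraformaldehyde in MeCN should give 3-[5-(1,3-dioxolan-2-yl)-2-methoxyphenyl]-6-ethoxy-2-hydroxy-4-(triisopropylsilyloxy)benzaldehyde F4. Addition of lithium acetylide 14 (two equivalents, THF, −78 → 0 °C) gives the propargylic alcohol 1-{3-[5-(1,3-dioxolan-2-yl)-2-methoxyphenyl]-6-ethoxy-2-hydroxy-4-(triisopropylsilyloxy)phenyl}-3-(4-isopropoxyphenyl)prop-2-yn-1-ol F5. MnO2 in CH2Cl2 oxidises it to the ynone 1-{3-[5-(1,3-dioxolan-2-yl)-2-methoxyphenyl]-6-ethoxy-2-hydroxy-4-(triisopropylsilyloxy)phenyl}-3-(4-isopropoxyphenyl)prop-2-yn-1-one F6. Et2NH in EtOH should induce 6-endo closure to flavone acetal 18, and 1 M aq. HCl in THF then gives 19.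

Step 2. Addition of dibromomethyllithium to the ortho-methoxy ester may be incomplete, excess butyllithium may lithiate the anisole ring on warming, silylation may go to carbon, and the siloxyalkyne may hydrolyse on isolation. The fallback makes the ynolate by oxidising an acetylide; it sets out from 2 and returns at 5. LiAlH4 in THF at 0 °C gives [5-(1,3-dioxolan-2-yl)-2-methoxyphenyl]methanol F7, and MnO2 in CH2Cl2 gives 5-(1,3-dioxolan-2-yl)-2-methoxybenzaldehyde F8. Ohira–Bestmann homologation (dimethyl (1-diazo-2-oxopropyl)phosphonate, K2CO3, MeOH) gives 2-(3-ethynyl-4-methoxyphenyl)-1,3-dioxolane F9. Deprotonation with n-BuLi and oxidation of the acetylide with lithium tert-butylperoxide (THF, −78 → 0 °C) should give ynolate 4, which i-Pr3SiOSO2CF3 silylates on oxygen to 5.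

**Further compounds**
F1 | step 3 | 3-ethoxybut-3-en-2-one | CC(=O)C(=C)OCC
F2 | step 3 | 5-ethoxy-1,1,1-trifluorohex-5-ene-2,4-dione | C=C(OCC)C(=O)CC(=O)C(F)(F)F
F3 | step 3 | 1-diazo-3-ethoxybut-3-en-2-one | C=C(OCC)C(=O)C=[N+]=[N-]
F4 | step 6 | 3-[5-(1,3-dioxolan-2-yl)-2-methoxyphenyl]-6-ethoxy-2-hydroxy-4-(triisopropylsilyloxy)benzaldehyde | O=Cc1c(O)c(-c2cc(C3OCCO3)ccc2OC)c(O[Si](C(C)C)(C(C)C)C(C)C)cc1OCC
F5 | step 6 | 1-{3-[5-(1,3-dioxolan-2-yl)-2-methoxyphenyl]-6-ethoxy-2-hydroxy-4-(triisopropylsilyloxy)phenyl}-3-(4-isopropoxyphenyl)prop-2-yn-1-ol (racemic) | OC(C#Cc1ccc(OC(C)C)cc1)c1c(O)c(-c2cc(C3OCCO3)ccc2OC)c(O[Si](C(C)C)(C(C)C)C(C)C)cc1OCC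
F6 | step 6 | 1-{3-[5-(1,3-dioxolan-2-yl)-2-methoxyphenyl]-6-ethoxy-2-hydroxy-4-(triisopropylsilyloxy)phenyl}-3-(4-isopropoxyphenyl)prop-2-yn-1-one | O=C(C#Cc1ccc(OC(C)C)cc1)c1c(O)c(-c2cc(C3OCCO3)ccc2OC)c(O[Si](C(C)C)(C(C)C)C(C)C)cc1OCC
F7 | step 2 | [5-(1,3-dioxolan-2-yl)-2-methoxyphenyl]methanol | OCc1cc(C2OCCO2)ccc1OC
F8 | step 2 | 5-(1,3-dioxolan-2-yl)-2-methoxybenzaldehyde | O=Cc1cc(C2OCCO2)ccc1OC
F9 | step 2 | 2-(3-ethynyl-4-methoxyphenyl)-1,3-dioxolane | C#Cc1cc(C2OCCO2)ccc1OC
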